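C1, C3–C8a are the isochromene positions of the target; C2′–C5′ are the oxolane positions.
1. Last operations: C5 chlorination, and before it closure of the pyran ring by 6-endo oxa-Michael-type addition of the C1 hydroxyl to C3 of a 3-alkynylcyclohexenone.
2. The enynone comes from late union of two fragments: 1,2-addition of a side-chain lithium acetylide (C3/C4) to a cyclohexenone whose carbonyl is C4a, then oxidative 1,3-carbonyl transposition to C6.
3. The cyclohexenone (key ring) is closed by intramolecular aldol of a C4a methyl ketone (C5) onto a non-enolisable C6 aldehyde, then dehydration; C8a/C8 come from an Evans syn-aldol of a crotonate imide with methacrolein, C7 from a hydroxyl-directed epoxidation.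
4. Side chain: Brown (Z)-crotylation of methacrolein (C2′/C3′), Williamson oxolane closure, chelation-controlled diynyl Grignard addition (tertiary carbinol), directed trans-reduction to the (E)-enyne.
5. Ring order: oxolane (side-chain branch) and cyclohexenone (core branch) are built independently; the pyran ring is formed last.

Assumption: (+)-Ipc2BOMe is the enantiomer made from (−)-α-pinene (Re-face delivery to aldehydes), and commercial chiral reagents are enantiopure.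

**Core fragment (steps 1–12)**

Step 1
Reactants: 1 (R)-4-benzyl-1,3-oxazolidin-2-one; 2 (E)-but-2-enoyl chloride
Product: 4 (R)-4-benzyl-3-[(E)-but-2-enoyl]-1,3-oxazolidin-2-one, via lithium oxazolidinide 3 (not isolated)
Conditions: n-BuLi, THF, −78 °C; then 2, −78 → 0 °C
Reagents that add atoms: none
Why: N-acylation of the lithiated Evans auxiliary by the acid chloride, which forms no new stereocentre and leaves the auxiliary centre untouched.

Step 2
Reactants: 4 (R)-4-benzyl-3-[(E)-but-2-enoyl]-1,3-oxazolidin-2-one; 5 2-methylprop-2-enal (methacrolein)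
Product: 7 (4R)-4-benzyl-3-[(2R,3R)-2-ethenyl-3-hydroxy-4-methylpent-4-enoyl]-1,3-oxazolidin-2-one, via boron dienolate 6 (not isolated)
Conditions: Bu2BOTf, Et3N, CH2Cl2, −78 → 0 °C; then 5, −78 → 0 °C; pH 7 buffer, MeOH, H2O2
Reagents that add atoms: none
Why: Evans syn-aldol of the crotonate imide through its (Z)-boron dienolate, which reacts at the α-carbon in a Zimmerman–Traxler chair on the face away from the benzyl group and so sets C8a and C8 as the (2R,3R)-syn pair; the vinyl group is the latent C4a acetyl.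

Step 3
Reactants: 7 (4R)-4-benzyl-3-[(2R,3R)-2-ethenyl-3-hydroxy-4-methylpent-4-enoyl]-1,3-oxazolidin-2-one
Product: 8 (2S,3R)-2-ethenyl-4-methylpent-4-ene-1,3-diol
Conditions: LiBH4, MeOH (1 equiv), THF, 0 °C
Reagents that add atoms: none
Why: Reductive cleavage of the N-acyl oxazolidinone to the primary alcohol (C1) without touching either stereocentre (the descriptor at C8a changes only through priorities).

Step 4
Reactants: 8 (2S,3R)-2-ethenyl-4-methylpent-4-ene-1,3-diol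
Product: 9 (3R,4S)-4-({[tert-butyl(dimethyl)silyl]oxy}methyl)-2-methylhexa-1,5-dien-3-ol
Conditions: TBSCl, imidazole, CH2Cl2, 0 °C
Reagents that add atoms: tert-butyldimethylsilyl chloride, CC(C)(C)[Si](C)(C)Cl
Why: Selective silylation of the primary hydroxyl over the hindered secondary allylic one, leaving the C8 hydroxyl free to direct the next step.

Step 5
Reactants: 9 (3R,4S)-4-({[tert-butyl(dimethyl)silyl]oxy}methyl)-2-methylhexa-1,5-dien-3-ol
Product: 10 (1R,2S)-2-({[tert-butyl(dimethyl)silyl]oxy}methyl)-1-[(2S)-2-methyloxiran-2-yl]but-3-en-1-ol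
Conditions: VO(acac)2 (5 mol %), t-BuOOH, CH2Cl2, 0 °C → rt
Reagents that add atoms: tert-butyl hydroperoxide, CC(C)(C)OO
Why: Hydroxyl-directed vanadium-catalysed epoxidation attacks only the allylic 1,1-disubstituted alkene, and the A(1,2)-strain-controlled transition state gives the erythro epoxy alcohol, which sets C7.

Step 6
Reactants: 10 (1R,2S)-2-({[tert-butyl(dimethyl)silyl]oxy}methyl)-1-[(2S)-2-methyloxiran-2-yl]but-3-en-1-ol
Product: 11 (2S,3R,4S)-4-({[tert-butyl(dimethyl)silyl]oxy}methyl)-2,3-dihydroxy-2-methylhex-5-en-1-yl benzoate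
Conditions: Ti(OiPr)4, PhCO2H, CH2Cl2, rt
Reagents that add atoms: benzoic acid, O=C(O)c1ccccc1
Why: Titanium-mediated opening of the 2,3-epoxy alcohol at the carbon remote from the carbinol (the primary C6) is an SN2 displacement at CH2, so the C7–O bond and its configuration are kept.

Step 7
Reactants: 11 (2S,3R,4S)-4-({[tert-butyl(dimethyl)silyl]oxy}methyl)-2,3-dihydroxy-2-methylhex-5-en-1-yl benzoate
Product: 12 {(4S,5R)-5-[(2S)-1-{[tert-butyl(dimethyl)silyl]oxy}but-3-en-2-yl]-2,2,4-trimethyl-1,3-dioxolan-4-yl}methyl benzoate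
Conditions: 2-methoxypropene, PPTS (cat.), CH2Cl2, 0 °C
Reagents that add atoms: 2-methoxypropene, COC(C)=C
Why: Acetonide formation on the only free 1,2-diol (C7/C8) by acid-catalysed ketal exchange, which does not touch any C–O bond at the stereocentres.

Step 8
Reactants: 12 {(4S,5R)-5-[(2S)-1-{[tert-butyl(dimethyl)silyl]oxy}but-3-en-2-yl]-2,2,4-trimethyl-1,3-dioxolan-4-yl}methyl benzoate
Product: 13 {(4S,5R)-5-[(2S)-1-{[tert-butyl(dimethyl)silyl]oxy}but-3-en-2-yl]-2,2,4-trimethyl-1,3-dioxolan-4-yl}methanol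
Conditions: K2CO3 (cat.), MeOH, rt
Reagents that add atoms: none
Why: Base-catalysed transesterification removes the benzoate before any epimerisable ketone is present, while the silyl ether and acetonide are stable.

Step 9
Reactants: 13 {(4S,5R)-5-[(2S)-1-{[tert-butyl(dimethyl)silyl]oxy}but-3-en-2-yl]-2,2,4-trimethyl-1,3-dioxolan-4-yl}methanol
Product: 14 (3S)-4-{[tert-butyl(dimethyl)silyl]oxy}-3-[(4R,5S)-5-(hydroxymethyl)-2,2,5-trimethyl-1,3-dioxolan-4-yl]butan-2-one
Conditions: PdCl2 (10 mol %), Cu(OAc)2 (20 mol %), O2 (1 atm), DMA/H2O 7:1, rt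
Reagents that add atoms: water, O
Why: Tsuji–Wacker oxidation converts the monosubstituted vinyl group with Markovnikov selectivity into the C4a methyl ketone under acetate-buffered conditions that spare the acetonide, the silyl ether and the C8a centre.

Step 10
Reactants: 14 (3S)-4-{[tert-butyl(dimethyl)silyl]oxy}-3-[(4R,5S)-5-(hydroxymethyl)-2,2,5-trimethyl-1,3-dioxolan-4-yl]butan-2-one
Product: 15 (4R,5R)-5-[(2S)-1-{[tert-butyl(dimethyl)silyl]oxy}-3-oxobutan-2-yl]-2,2,4-trimethyl-1,3-dioxolane-4-carbaldehyde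
Conditions: Dess–Martin periodinane, NaHCO3, CH2Cl2, 0 °C → rt
Reagents that add atoms: none
Why: Buffered Dess–Martin oxidation of the primary alcohol gives the non-enolisable C6 aldehyde under neutral conditions that do not epimerise C8a.

Step 11
Reactants: 15 (4R,5R)-5-[(2S)-1-{[tert-butyl(dimethyl)silyl]oxy}-3-oxobutan-2-yl]-2,2,4-trimethyl-1,3-dioxolane-4-carbaldehyde
Product: 17 (4S,5R,6S)-6-({[tert-butyl(dimethyl)silyl]oxy}methyl)-3-hydroxy-4,5-(isopropylidenedioxy)-4-methylcyclohexan-1-one (both C3 epimers), via boron enolate 16 (not isolated)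
Conditions: Bu2BOTf, iPr2NEt, CH2Cl2, −78 → 0 °C; pH 7 buffer, MeOH, H2O2
Reagents that add atoms: none
Why: Intramolecular boron-mediated aldol (6-exo-trig): soft enolisation takes the methyl side of the ketone, the aldehyde cannot enolise, and the cis disposition of the two chains on the dioxolane pre-organises the ring closure, with the new carbinol centre removed in the next step.

Step 12
Reactants: 17 (4S,5R,6S)-6-({[tert-butyl(dimethyl)silyl]oxy}methyl)-3-hydroxy-4,5-(isopropylidenedioxy)-4-methylcyclohexan-1-one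
Product: 19 (4S,5R,6S)-6-({[tert-butyl(dimethyl)silyl]oxy}methyl)-4,5-(isopropylidenedioxy)-4-methylcyclohex-2-en-1-one, via mesylate 18 (not isolated)
Conditions: MsCl, Et3N, CH2Cl2, 0 °C; then DBU, 0 °C → rt
Reagents that add atoms: none
Why: Mesylation and E1cB elimination through the C5 enolate complete the aldol condensation to the enone, the good leaving group making elimination faster than enolisation towards C8a.

**Side-chain fragment (steps 13–21)**

Step 13
Reactants: 20 (Z)-but-2-ene; 5 2-methylprop-2-enal (methacrolein)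
Product: 23 (3R,4S)-2,4-dimethylhexa-1,5-dien-3-ol, via (Z)-crotylpotassium 21 (not isolated), via (Z)-crotyldiisopinocampheylborane 22 (not isolated)
Conditions: KOtBu, n-BuLi, THF, −78 → −45 °C; (+)-Ipc2BOMe, −78 °C; BF3·OEt2; then 5, −78 °C; NaOH, H2O2, 0 °C → rt
Reagents that add atoms: none
Why: Brown asymmetric crotylboration: the (Z)-crotylborane reacts through a closed chair transition state to give the syn adduct, and the (+)-Ipc groups direct Re-face attack, setting C2′ (R) and C3′ (S).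

Step 14
Reactants: 23 (3R,4S)-2,4-dimethylhexa-1,5-dien-3-ol
Product: 25 (3S,4R)-3,5-dimethylhex-5-ene-1,4-diol, via organoborane 24 (not isolated)
Conditions: Sia2BH (from BH3·THF and 2-methylbut-2-ene, 2.2 equiv), THF, 0 °C; NaOH, H2O2
Reagents that add atoms: hydrogen peroxide, OO
Why: Anti-Markovnikov hydroboration–oxidation with the bulky dialkylborane, which is selective for the monosubstituted vinyl group over the hindered 1,1-disubstituted alkene and does not affect the stereocentres.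

Step 15
Reactants: 25 (3S,4R)-3,5-dimethylhex-5-ene-1,4-diol
Product: 26 (3S,4R)-4-hydroxy-3,5-dimethylhex-5-en-1-yl 4-methylbenzenesulfonate
Conditions: TsCl, pyridine, CH2Cl2, 0 °C
Reagents that add atoms: 4-methylbenzenesulfonyl chloride, Cc1ccc(cc1)S(=O)(=O)Cl
Why: Selective sulfonylation of the primary hydroxyl over the hindered secondary allylic one activates C5′ for ring closure.

Step 16
Reactants: 26 (3S,4R)-4-hydroxy-3,5-dimethylhex-5-en-1-yl 4-methylbenzenesulfonate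
Product: 27 (2R,3S)-3-methyl-2-(prop-1-en-2-yl)oxolane
Conditions: NaH, THF, 0 °C → rt (volatile product, solution carried on)
Reagents that add atoms: none
Why: Intramolecular Williamson etherification (5-exo-tet) at the primary tosylate closes the oxolane without breaking a bond at C2′ or C3′, so the 2,3-cis relationship from the syn crotylation is kept.

Step 17
Reactants: 27 (2R,3S)-3-methyl-2-(prop-1-en-2-yl)oxolane
Product: 29 1-[(2R,3S)-3-methyloxolan-2-yl]ethan-1-one, via ozonide 28 (not isolated)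
Conditions: O3, CH2Cl2, −78 °C; then Me2S, −78 °C → rt
Reagents that add atoms: ozone, [O-][O+]=O
Why: Ozonolysis with reductive work-up cleaves the isopropenyl group to the methyl ketone under neutral conditions that do not epimerise the α-alkoxy centre C2′.

Step 18
Reactants: 29 1-[(2R,3S)-3-methyloxolan-2-yl]ethan-1-one; 30 1,4-bis(trimethylsilyl)buta-1,3-diyne
Product: 33 (2R)-2-[(2R,3S)-3-methyloxolan-2-yl]-6-(trimethylsilyl)hexa-3,5-diyn-2-ol, via lithium diynide 31 (not isolated), via diynylmagnesium bromide 32 (not isolated)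
Conditions: 30, MeLi·LiBr, THF, rt; MgBr2·OEt2, −78 °C; then 29, −78 → −30 °C; NH4Cl (aq)
Reagents that add atoms: none
Why: Cram-chelate-controlled Grignard addition: magnesium bridges the carbonyl and ring oxygens and the diynyl group attacks from the C2′–H side of the chelate, giving the (R)-tertiary carbinol.

Step 19
Reactants: 33 (2R)-2-[(2R,3S)-3-methyloxolan-2-yl]-6-(trimethylsilyl)hexa-3,5-diyn-2-ol
Product: 34 (2R,3E)-2-[(2R,3S)-3-methyloxolan-2-yl]-6-(trimethylsilyl)hex-3-en-5-yn-2-ol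
Conditions: LiAlH4, THF, 0 °C → rt
Reagents that add atoms: none
Why: Hydroxyl-directed trans-hydroalumination reduces only the alkyne next to the alkoxide, giving the (E)-alkene and leaving the silylated alkyne intact.

Step 20
Reactants: 34 (2R,3E)-2-[(2R,3S)-3-methyloxolan-2-yl]-6-(trimethylsilyl)hex-3-en-5-yn-2-ol
Product: 35 triethyl({(2R,3E)-2-[(2R,3S)-3-methyloxolan-2-yl]-6-(trimethylsilyl)hex-3-en-5-yn-2-yl}oxy)silane
Conditions: TESOTf, 2,6-lutidine, CH2Cl2, −78 → 0 °C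
Reagents that add atoms: triethylsilyl trifluoromethanesulfonate, CC[Si](CC)(CC)OS(=O)(=O)C(F)(F)F
Why: Silylation of the tertiary allylic alcohol with the reactive silyl triflate masks it so that it cannot take part in the later oxidative allylic transposition.

Step 21
Reactants: 35 triethyl({(2R,3E)-2-[(2R,3S)-3-methyloxolan-2-yl]-6-(trimethylsilyl)hex-3-en-5-yn-2-yl}oxy)silane
Product: 36 triethyl({(2R,3E)-2-[(2R,3S)-3-methyloxolan-2-yl]hex-3-en-5-yn-2-yl}oxy)silane
Conditions: K2CO3, MeOH, rt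
Reagents that add atoms: none
Why: Methanolysis cleaves the alkynyl C–Si bond selectively, freeing the terminal alkyne while the hindered tertiary silyl ether survives.

**Fragment union and end game (steps 22–26)**

Step 22
Reactants: 36 triethyl({(2R,3E)-2-[(2R,3S)-3-methyloxolan-2-yl]hex-3-en-5-yn-2-yl}oxy)silane; 19 (4S,5R,6S)-6-({[tert-butyl(dimethyl)silyl]oxy}methyl)-4,5-(isopropylidenedioxy)-4-methylcyclohex-2-en-1-one
Product: 38 (4S,5R,6S)-6-({[tert-butyl(dimethyl)silyl]oxy}methyl)-4,5-(isopropylidenedioxy)-4-methyl-1-{(3E,5R)-5-[(2R,3S)-3-methyloxolan-2-yl]-5-[(triethylsilyl)oxy]hex-3-en-1-yn-1-yl}cyclohex-2-en-1-ol (both C1 epimers), via lithium acetylide 37 (not isolated)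
Conditions: 36, n-BuLi, THF, −78 °C; then 19, −78 → −40 °C; NH4Cl (aq)
Reagents that add atoms: none
Why: 1,2-addition of the lithium acetylide to the enone carbonyl joins the fragments at C4–C4a, and both carbinol epimers are used because this carbon becomes sp2 in the next step.

Step 23
Reactants: 38 (4S,5R,6S)-6-({[tert-butyl(dimethyl)silyl]oxy}methyl)-4,5-(isopropylidenedioxy)-4-methyl-1-{(3E,5R)-5-[(2R,3S)-3-methyloxolan-2-yl]-5-[(triethylsilyl)oxy]hex-3-en-1-yn-1-yl}cyclohex-2-en-1-ol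
Product: 39 (4S,5R,6R)-4-({[tert-butyl(dimethyl)silyl]oxy}methyl)-5,6-(isopropylidenedioxy)-6-methyl-3-{(3E,5R)-5-[(2R,3S)-3-methyloxolan-2-yl]-5-[(triethylsilyl)oxy]hex-3-en-1-yn-1-yl}cyclohex-2-en-1-one
Conditions: pyridinium chlorochromate [C5H5NH][CrO3Cl], 4 Å molecular sieves, CH2Cl2, rt
Reagents that add atoms: pyridinium chlorochromate, [O-][Cr](=O)(=O)Cl.c1cc[nH+]cc1
Why: Babler–Dauben oxidative 1,3-transposition: the tertiary allylic chromate ester shifts to C6 by a [3,3] rearrangement and is oxidised there, giving the C6 ketone and the C4a=C5 alkene without touching a stereocentre.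

Step 24
Reactants: 39 (4S,5R,6R)-4-({[tert-butyl(dimethyl)silyl]oxy}methyl)-5,6-(isopropylidenedioxy)-6-methyl-3-{(3E,5R)-5-[(2R,3S)-3-methyloxolan-2-yl]-5-[(triethylsilyl)oxy]hex-3-en-1-yn-1-yl}cyclohex-2-en-1-one
Product: 40 (4S,5R,6R)-5,6-dihydroxy-3-{(3E,5R)-5-hydroxy-5-[(2R,3S)-3-methyloxolan-2-yl]hex-3-en-1-yn-1-yl}-4-(hydroxymethyl)-6-methylcyclohex-2-en-1-one
Conditions: CF3CO2H/H2O/THF (3:1:1), 0 °C → rt
Reagents that add atoms: none
Why: Acid hydrolysis removes the acetonide, the primary TBS ether and the tertiary TES ether in one operation at the enynone stage, before the acid-sensitive dienol ether exists; any pyran formed here is the product of the next step.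

Step 25
Reactants: 40 (4S,5R,6R)-5,6-dihydroxy-3-{(3E,5R)-5-hydroxy-5-[(2R,3S)-3-methyloxolan-2-yl]hex-3-en-1-yn-1-yl}-4-(hydroxymethyl)-6-methylcyclohex-2-en-1-one
Product: 41 (7R,8R,8aS)-7,8-dihydroxy-3-{(1E,3R)-3-hydroxy-3-[(2R,3S)-3-methyloxolan-2-yl]but-1-en-1-yl}-7-methyl-1,7,8,8a-tetrahydro-6H-isochromen-6-one
Conditions: AgOSO2CF3 (10 mol %), THF, 0 °C → rt, dark
Reagents that add atoms: none
Why: Silver-assisted 6-endo-dig intramolecular oxa-Michael-type (1,6-conjugate) addition of the C1 hydroxyl to the alkyne terminus C3, which the enone polarises; the C8 hydroxyl cannot compete because its ring would place an alkene at a bridgehead.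

Step 26
Reactants: 41 (7R,8R,8aS)-7,8-dihydroxy-3-{(1E,3R)-3-hydroxy-3-[(2R,3S)-3-methyloxolan-2-yl]but-1-en-1-yl}-7-methyl-1,7,8,8a-tetrahydro-6H-isochromen-6-one
Product: 42 (7R,8R,8aS)-5-chloro-7,8-dihydroxy-3-{(1E,3R)-3-hydroxy-3-[(2R,3S)-3-methyloxolan-2-yl]but-1-en-1-yl}-7-methyl-1,7,8,8a-tetrahydro-6H-isochromen-6-one
Conditions: N-chlorosuccinimide (1.05 equiv), MeCN, 0 °C
Reagents that add atoms: N-chlorosuccinimide, O=C1CCC(=O)N1Cl
Why: Electrophilic chlorination at C5, the nucleophilic α-carbon of the doubly vinylogous ester (pyran O–C3=C4–C4a=C5–C6=O), followed by loss of the C5 proton, as in the C5 halogenation of azaphilones.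

**Compound list**

1 | (R)-4-benzyl-1,3-oxazolidin-2-one | O=C1N[C@H](Cc2ccccc2)CO1 | starting material
2 | (E)-but-2-enoyl chloride | C/C=C/C(Cl)=O | starting material
3 | lithium (R)-4-benzyl-2-oxo-1,3-oxazolidin-3-ide | [Li]N1[C@H](Cc2ccccc2)COC1=O | intermediate
4 | (R)-4-benzyl-3-[(E)-but-2-enoyl]-1,3-oxazolidin-2-one | C/C=C/C(=O)N1[C@H](Cc2ccccc2)COC1=O | intermediate
5 | 2-methylprop-2-enal (methacrolein) | CC(=C)C=O | starting material
6 | (Z)-dibutylboron dienolate of 4 | C=C/C=C(\OB(CCCC)CCCC)N1[C@H](Cc2ccccc2)COC1=O | intermediate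
7 | (4R)-4-benzyl-3-[(2R,3R)-2-ethenyl-3-hydroxy-4-methylpent-4-enoyl]-1,3-oxazolidin-2-one | C=C(C)[C@H](O)[C@@H](C=C)C(=O)N1[C@H](Cc2ccccc2)COC1=O | intermediate
8 | (2S,3R)-2-ethenyl-4-methylpent-4-ene-1,3-diol | C=C(C)[C@H](O)[C@@H](C=C)CO | intermediate
9 | (3R,4S)-4-({[tert-butyl(dimethyl)silyl]oxy}methyl)-2-methylhexa-1,5-dien-3-ol | C=C(C)[C@H](O)[C@@H](C=C)CO[Si](C)(C)C(C)(C)C | intermediate
10 | (1R,2S)-2-({[tert-butyl(dimethyl)silyl]oxy}methyl)-1-[(2S)-2-methyloxiran-2-yl]but-3-en-1-ol | C[C@]1(CO1)[C@H](O)[C@@H](C=C)CO[Si](C)(C)C(C)(C)C | intermediate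
11 | (2S,3R,4S)-4-({[tert-butyl(dimethyl)silyl]oxy}methyl)-2,3-dihydroxy-2-methylhex-5-en-1-yl benzoate | O=C(OC[C@](C)(O)[C@H](O)[C@@H](C=C)CO[Si](C)(C)C(C)(C)C)c1ccccc1 | intermediate
12 | {(4S,5R)-5-[(2S)-1-{[tert-butyl(dimethyl)silyl]oxy}but-3-en-2-yl]-2,2,4-trimethyl-1,3-dioxolan-4-yl}methyl benzoate | O=C(OC[C@]1(C)OC(C)(C)O[C@@H]1[C@@H](C=C)CO[Si](C)(C)C(C)(C)C)c1ccccc1 | intermediate
13 | {(4S,5R)-5-[(2S)-1-{[tert-butyl(dimethyl)silyl]oxy}but-3-en-2-yl]-2,2,4-trimethyl-1,3-dioxolan-4-yl}methanol | OC[C@]1(C)OC(C)(C)O[C@@H]1[C@@H](C=C)CO[Si](C)(C)C(C)(C)C | intermediate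
14 | (3S)-4-{[tert-butyl(dimethyl)silyl]oxy}-3-[(4R,5S)-5-(hydroxymethyl)-2,2,5-trimethyl-1,3-dioxolan-4-yl]butan-2-one | OC[C@]1(C)OC(C)(C)O[C@@H]1[C@@H](C(C)=O)CO[Si](C)(C)C(C)(C)C | intermediate
15 | (4R,5R)-5-[(2S)-1-{[tert-butyl(dimethyl)silyl]oxy}-3-oxobutan-2-yl]-2,2,4-trimethyl-1,3-dioxolane-4-carbaldehyde | O=C[C@]1(C)OC(C)(C)O[C@@H]1[C@@H](C(C)=O)CO[Si](C)(C)C(C)(C)C | intermediate
16 | dibutylboron enolate of the methyl ketone of 15 | O=C[C@]1(C)OC(C)(C)O[C@@H]1[C@@H](C(=C)OB(CCCC)CCCC)CO[Si](C)(C)C(C)(C)C | intermediate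
17 | (4S,5R,6S)-6-({[tert-butyl(dimethyl)silyl]oxy}methyl)-3-hydroxy-4,5-(isopropylidenedioxy)-4-methylcyclohexan-1-one (both C3 epimers) | O=C1CC(O)[C@]2(C)OC(C)(C)O[C@@H]2[C@@H]1CO[Si](C)(C)C(C)(C)C | intermediate
18 | methanesulfonate of 17 | O=C1CC(OS(C)(=O)=O)[C@]2(C)OC(C)(C)O[C@@H]2[C@@H]1CO[Si](C)(C)C(C)(C)C | intermediate
19 | (4S,5R,6S)-6-({[tert-butyl(dimethyl)silyl]oxy}methyl)-4,5-(isopropylidenedioxy)-4-methylcyclohex-2-en-1-one | O=C1C=C[C@]2(C)OC(C)(C)O[C@@H]2[C@@H]1CO[Si](C)(C)C(C)(C)C | intermediate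
20 | (Z)-but-2-ene | C/C=C\C | starting material
21 | (Z)-but-2-en-1-ylpotassium | C/C=C\C[K] | intermediate
22 | (Z)-but-2-en-1-yl-bis[(+)-isopinocampheyl]borane | C/C=C\CB([C@H]1C[C@H]2C[C@@H]([C@@H]1C)C2(C)C)[C@H]1C[C@H]2C[C@@H]([C@@H]1C)C2(C)C | intermediate
23 | (3R,4S)-2,4-dimethylhexa-1,5-dien-3-ol | C=C[C@H](C)[C@@H](O)C(C)=C | intermediate
24 | bis(disiamylboryl) adduct of 23 (C-boryl at C6, O-boryl at O3) | CC(C)C(C)B(C(C)C(C)C)CC[C@H](C)[C@@H](OB(C(C)C(C)C)C(C)C(C)C)C(C)=C | intermediate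
25 | (3S,4R)-3,5-dimethylhex-5-ene-1,4-diol | OCC[C@H](C)[C@@H](O)C(C)=C | intermediate
26 | (3S,4R)-4-hydroxy-3,5-dimethylhex-5-en-1-yl 4-methylbenzenesulfonate | Cc1ccc(cc1)S(=O)(=O)OCC[C@H](C)[C@@H](O)C(C)=C | intermediate
27 | (2R,3S)-3-methyl-2-(prop-1-en-2-yl)oxolane | C[C@H]1CCO[C@H]1C(C)=C | intermediate
28 | 3-methyl-3-[(2R,3S)-3-methyloxolan-2-yl]-1,2,4-trioxolane | C[C@H]1CCO[C@H]1C1(C)OCOO1 | intermediate
29 | 1-[(2R,3S)-3-methyloxolan-2-yl]ethan-1-one | C[C@H]1CCO[C@H]1C(C)=O | intermediate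
30 | 1,4-bis(trimethylsilyl)buta-1,3-diyne | C[Si](C)(C)C#CC#C[Si](C)(C)C | starting material
31 | [4-(trimethylsilyl)buta-1,3-diyn-1-yl]lithium | [Li]C#CC#C[Si](C)(C)C | intermediate
32 | [4-(trimethylsilyl)buta-1,3-diyn-1-yl]magnesium bromide | Br[Mg]C#CC#C[Si](C)(C)C | intermediate
33 | (2R)-2-[(2R,3S)-3-methyloxolan-2-yl]-6-(trimethylsilyl)hexa-3,5-diyn-2-ol | C[C@H]1CCO[C@H]1[C@](C)(O)C#CC#C[Si](C)(C)C | intermediate
34 | (2R,3E)-2-[(2R,3S)-3-methyloxolan-2-yl]-6-(trimethylsilyl)hex-3-en-5-yn-2-ol | C[C@H]1CCO[C@H]1[C@](C)(O)/C=C/C#C[Si](C)(C)C | intermediate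
35 | triethyl({(2R,3E)-2-[(2R,3S)-3-methyloxolan-2-yl]-6-(trimethylsilyl)hex-3-en-5-yn-2-yl}oxy)silane | C[C@H]1CCO[C@H]1[C@](C)(O[Si](CC)(CC)CC)/C=C/C#C[Si](C)(C)C | intermediate
36 | triethyl({(2R,3E)-2-[(2R,3S)-3-methyloxolan-2-yl]hex-3-en-5-yn-2-yl}oxy)silane | C[C@H]1CCO[C@H]1[C@](C)(O[Si](CC)(CC)CC)/C=C/C#C | intermediate
37 | lithium acetylide of 36 | C[C@H]1CCO[C@H]1[C@](C)(O[Si](CC)(CC)CC)/C=C/C#C[Li] | intermediate
38 | (4S,5R,6S)-6-({[tert-butyl(dimethyl)silyl]oxy}methyl)-4,5-(isopropylidenedioxy)-4-methyl-1-{(3E,5R)-5-[(2R,3S)-3-methyloxolan-2-yl]-5-[(triethylsilyl)oxy]hex-3-en-1-yn-1-yl}cyclohex-2-en-1-ol (both C1 epimers) | C[C@H]1CCO[C@H]1[C@](C)(O[Si](CC)(CC)CC)/C=C/C#CC3(O)C=C[C@]2(C)OC(C)(C)O[C@@H]2[C@@H]3CO[Si](C)(C)C(C)(C)C | intermediate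
39 | (4S,5R,6R)-4-({[tert-butyl(dimethyl)silyl]oxy}methyl)-5,6-(isopropylidenedioxy)-6-methyl-3-{(3E,5R)-5-[(2R,3S)-3-methyloxolan-2-yl]-5-[(triethylsilyl)oxy]hex-3-en-1-yn-1-yl}cyclohex-2-en-1-one | C[C@H]1CCO[C@H]1[C@](C)(O[Si](CC)(CC)CC)/C=C/C#CC3=CC(=O)[C@]2(C)OC(C)(C)O[C@@H]2[C@@H]3CO[Si](C)(C)C(C)(C)C | intermediate
40 | (4S,5R,6R)-5,6-dihydroxy-3-{(3E,5R)-5-hydroxy-5-[(2R,3S)-3-methyloxolan-2-yl]hex-3-en-1-yn-1-yl}-4-(hydroxymethyl)-6-methylcyclohex-2-en-1-one | C[C@H]1CCO[C@H]1[C@](C)(O)/C=C/C#CC3=CC(=O)[C@](C)(O)[C@H](O)[C@@H]3CO | intermediate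
41 | (7R,8R,8aS)-7,8-dihydroxy-3-{(1E,3R)-3-hydroxy-3-[(2R,3S)-3-methyloxolan-2-yl]but-1-en-1-yl}-7-methyl-1,7,8,8a-tetrahydro-6H-isochromen-6-one | C[C@H]1CCO[C@H]1[C@](C)(O)/C=C/C1=CC2=CC(=O)[C@](C)(O)[C@H](O)[C@@H]2CO1 | intermediate
42 | (7R,8R,8aS)-5-chloro-7,8-dihydroxy-3-{(1E,3R)-3-hydroxy-3-[(2R,3S)-3-methyloxolan-2-yl]but-1-en-1-yl}-7-methyl-1,7,8,8a-tetrahydro-6H-isochromen-6-one | C[C@H]1CCO[C@H]1[C@](C)(O)/C=C/C1=CC2=C(Cl)C(=O)[C@](C)(O)[C@H](O)[C@@H]2CO1 | target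

**Step count and risks**

Total step count: 26 (core fragment 12, side-chain fragment 9, union and end game 5).
Longest linear sequence: 17 steps (steps 1–12, then 22–26); 17/26 = 0.65.

The three steps most likely to fail:

Step 23 (oxidative 1,3-transposition with pyridinium chlorochromate). The tertiary alcohol is also propargylic, and the chromate must migrate to a C6 position flanked by a quaternary carbon. The fallback sets out from 17, the aldol before dehydration. Cerium-assisted (CeCl3) addition of two equivalents of the lithium acetylide 37 to the ketone of 17 gives the propargylic diol F1. Dess–Martin oxidation of its secondary C6 hydroxyl gives the β-hydroxy ketone F2. E1cB-type dehydration of the tertiary alcohol through the C5 position (Burgess reagent, toluene, 50 °C) then gives the enynone. The fallback comes back to the route at 39.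

Step 25 (6-endo cyclisation with AgOSO2CF3). 5-exo closure to an alkylidene oxolane or acid-induced loss of the tertiary allylic alcohol could compete. The fallback sets out from 40. Diethylamine (EtOH, rt) adds to the alkyne terminus C3 in an aza-Michael reaction to give the vinylogous amide F3. Brief warming with PPTS in wet THF lets the C1 hydroxyl displace the amine at C3 by addition–elimination, for which only the six-membered ring is possible. The fallback comes back to the route at 41.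

Step 26 (late C5 chlorination). Attack at C4 or at the side-chain diene, or over-chlorination, is possible on the unprotected compound. The fallback places chlorine before the fragment union and sets out from 19. Chlorine addition and dehydrochlorination (Cl2, CH2Cl2, −78 °C; then Et3N) give the 2-chloroenone F4. Addition of the lithium acetylide 37 gives the chloro carbinol F5, and oxidative transposition with pyridinium chlorochromate gives the chloro enynone F6. Hydrolysis with CF3CO2H/H2O/THF gives the deprotected chloro enynone F7, and silver-assisted 6-endo cyclisation as in step 25 closes the pyran. The fallback comes back to the route at 42.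

Further compounds
F1 | step 23 | (4S,5R,6S)-6-({[tert-butyl(dimethyl)silyl]oxy}methyl)-4,5-(isopropylidenedioxy)-4-methyl-1-{(3E,5R)-5-[(2R,3S)-3-methyloxolan-2-yl]-5-[(triethylsilyl)oxy]hex-3-en-1-yn-1-yl}cyclohexane-1,3-diol (epimers at C1 and C3) | C[C@H]1CCO[C@H]1[C@](C)(O[Si](CC)(CC)CC)/C=C/C#CC3(O)CC(O)[C@]2(C)OC(C)(C)O[C@@H]2[C@@H]3CO[Si](C)(C)C(C)(C)C
F2 | step 23 | (2R,3R,4S)-4-({[tert-butyl(dimethyl)silyl]oxy}methyl)-5-hydroxy-2,3-(isopropylidenedioxy)-2-methyl-5-{(3E,5R)-5-[(2R,3S)-3-methyloxolan-2-yl]-5-[(triethylsilyl)oxy]hex-3-en-1-yn-1-yl}cyclohexan-1-one (epimers at C5) | C[C@H]1CCO[C@H]1[C@](C)(O[Si](CC)(CC)CC)/C=C/C#CC3(O)CC(=O)[C@]2(C)OC(C)(C)O[C@@H]2[C@@H]3CO[Si](C)(C)C(C)(C)C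
F3 | step 25 | (4S,5R,6R)-3-{(3E,5R)-2-(diethylamino)-5-hydroxy-5-[(2R,3S)-3-methyloxolan-2-yl]hexa-1,3-dien-1-yl}-5,6-dihydroxy-4-(hydroxymethyl)-6-methylcyclohex-2-en-1-one | C[C@H]1CCO[C@H]1[C@](C)(O)/C=C/C(N(CC)CC)=CC3=CC(=O)[C@](C)(O)[C@H](O)[C@@H]3CO
F4 | step 26 | (4S,5R,6S)-6-({[tert-butyl(dimethyl)silyl]oxy}methyl)-2-chloro-4,5-(isopropylidenedioxy)-4-methylcyclohex-2-en-1-one | O=C1C(Cl)=C[C@]2(C)OC(C)(C)O[C@@H]2[C@@H]1CO[Si](C)(C)C(C)(C)C
F5 | step 26 | (4S,5R,6S)-6-({[tert-butyl(dimethyl)silyl]oxy}methyl)-2-chloro-4,5-(isopropylidenedioxy)-4-methyl-1-{(3E,5R)-5-[(2R,3S)-3-methyloxolan-2-yl]-5-[(triethylsilyl)oxy]hex-3-en-1-yn-1-yl}cyclohex-2-en-1-ol (both C1 epimers) | C[C@H]1CCO[C@H]1[C@](C)(O[Si](CC)(CC)CC)/C=C/C#CC3(O)C(Cl)=C[C@]2(C)OC(C)(C)O[C@@H]2[C@@H]3CO[Si](C)(C)C(C)(C)C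
F6 | step 26 | (4S,5R,6R)-4-({[tert-butyl(dimethyl)silyl]oxy}methyl)-2-chloro-5,6-(isopropylidenedioxy)-6-methyl-3-{(3E,5R)-5-[(2R,3S)-3-methyloxolan-2-yl]-5-[(triethylsilyl)oxy]hex-3-en-1-yn-1-yl}cyclohex-2-en-1-one | C[C@H]1CCO[C@H]1[C@](C)(O[Si](CC)(CC)CC)/C=C/C#CC3=C(Cl)C(=O)[C@]2(C)OC(C)(C)O[C@@H]2[C@@H]3CO[Si](C)(C)C(C)(C)C
F7 | step 26 | (4S,5R,6R)-2-chloro-5,6-dihydroxy-3-{(3E,5R)-5-hydroxy-5-[(2R,3S)-3-methyloxolan-2-yl]hex-3-en-1-yn-1-yl}-4-(hydroxymethyl)-6-methylcyclohex-2-en-1-one | C[C@H]1CCO[C@H]1[C@](C)(O)/C=C/C#CC3=C(Cl)C(=O)[C@](C)(O)[C@H](O)[C@@H]3CO
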